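## Retrosynthetic overview

1. The γ-lactone (the only ring of the target, closed last) comes from oxidative lactonization of a 1,4-diol: the primary CH2OH becomes C2 and the tertiary OH becomes the ring oxygen.
2. The C5–C1' bond comes from copper-catalysed opening of a 2-methyl-2-alkyloxirane at its CH2 by Ph(CH2)11MgBr; the bromide is made from 11-bromoundec-1-ene and iodobenzene by hydroboration/Suzuki coupling.
3. The C5 tertiary carbinol comes from Sharpless epoxidation of an (E)-2-methyl allylic alcohol, hydride opening at the CH carbon, and re-closure to the terminal oxirane (two transient oxiranes).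
4. The C4–C5 bond comes from Wittig olefination of an α-methyl aldehyde with Ph3P=C(Me)CO2Et.
5. The C3 methyl stereocentre comes from lipase desymmetrization of 2-methylpropane-1,3-diol.

Assumption: Pseudomonas fluorescens lipase acetylates the pro-S hydroxymethyl group of 1 (the sense I recall for this enzyme and substrate), so 2 is the (S)-monoacetate and the protecting-group order below follows from that.

## Route

Step 1
Reactants: 1 2-methylpropane-1,3-diol
Product: 2 (2S)-3-hydroxy-2-methylpropyl acetate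
Conditions: Pseudomonas fluorescens lipase (a triacylglycerol ester hydrolase, EC 3.1.1.3), vinyl acetate (3 equiv), CHCl3, rt, run until about 10% diacetate has formed
Reagents that add atoms: vinyl acetate, CC(=O)OC=C
Why: In this irreversible lipase-catalysed transesterification (enantioselective desymmetrization) the enzyme acetylates only one enantiotopic hydroxymethyl group of the prochiral diol, which sets the first stereocentre catalytically, and the minor enantiomer of the monoacetate is consumed faster to diacetate, which raises the ee.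

Step 2
Reactants: 2 (2S)-3-hydroxy-2-methylpropyl acetate
Product: 3 (2R)-3-[(tert-butyldiphenylsilyl)oxy]-2-methylpropyl acetate
Conditions: TBDPSCl (1.1 equiv), imidazole (2 equiv), CH2Cl2, 0 °C → rt
Reagents that add atoms: tert-butyldiphenylsilyl chloride, CC(C)(C)[Si](Cl)(c1ccccc1)c1ccccc1
Why: Imidazole-mediated silylation of the free primary alcohol is faster than 1,3-acyl migration and does not touch the stereocentre (the descriptor changes only through CIP priorities).

Step 3
Reactants: 3 (2R)-3-[(tert-butyldiphenylsilyl)oxy]-2-methylpropyl acetate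
Product: 4 (2R)-3-[(tert-butyldiphenylsilyl)oxy]-2-methylpropan-1-ol
Conditions: K2CO3 (0.3 equiv), MeOH, 0 °C
Reagents that add atoms: none
Why: Carbonate-catalysed methanolysis (transesterification) removes the acetate while the bulky TBDPS ether neither cleaves nor migrates at 0 °C, so the two ends of the diol are now differentiated in the required sense.

Step 4
Reactants: 4 (2R)-3-[(tert-butyldiphenylsilyl)oxy]-2-methylpropan-1-ol
Product: 5 (2S)-3-[(tert-butyldiphenylsilyl)oxy]-2-methylpropanal
Conditions: Dess–Martin periodinane (1.3 equiv), CH2Cl2, 0 °C → rt; crude aldehyde used at once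
Reagents that add atoms: none
Why: Dess–Martin oxidation is fast and non-basic, so the α-methyl aldehyde is formed without enolization.

Step 5
Reactants: 5 (2S)-3-[(tert-butyldiphenylsilyl)oxy]-2-methylpropanal; 6 ethyl 2-(triphenylphosphoranylidene)propanoate
Product: 7 ethyl (2E,4R)-5-[(tert-butyldiphenylsilyl)oxy]-2,4-dimethylpent-2-enoate
Conditions: CH2Cl2, rt → 40 °C
Reagents that add atoms: none
Why: Wittig olefination with the stabilized α-methyl ylide gives the (E)-trisubstituted enoate with high selectivity and is too weakly basic to epimerize the aldehyde.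

Step 6
Reactants: 7 ethyl (2E,4R)-5-[(tert-butyldiphenylsilyl)oxy]-2,4-dimethylpent-2-enoate
Product: 8 (2E,4R)-5-[(tert-butyldiphenylsilyl)oxy]-2,4-dimethylpent-2-en-1-ol
Conditions: i-Bu2AlH (2.5 equiv), CH2Cl2, −78 °C; aqueous potassium sodium tartrate work-up
Reagents that add atoms: none
Why: i-Bu2AlH reduces the conjugated ester by 1,2-hydride addition to the allylic alcohol and leaves the alkene and the silyl ether intact.

Step 7
Reactants: 8 (2E,4R)-5-[(tert-butyldiphenylsilyl)oxy]-2,4-dimethylpent-2-en-1-ol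
Product: 9 [(2R,3R)-3-[(2S)-1-[(tert-butyldiphenylsilyl)oxy]propan-2-yl]-2-methyloxiran-2-yl]methanol
Conditions: Ti(OiPr)4 (10 mol %), D-(−)-diethyl tartrate (12 mol %), t-BuOOH (2 equiv, in decane), 4 Å MS, CH2Cl2, −20 °C
Reagents that add atoms: tert-butyl hydroperoxide, CC(C)(C)OO
Why: In this Sharpless asymmetric epoxidation the titanium–D-tartrate catalyst delivers oxygen to one face of the allylic alcohol under reagent control (the remote C4 methyl has little influence), which sets the tertiary C–O stereocentre as (2R) and keeps the E geometry as the trans epoxide.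

Step 8
Reactants: 9 [(2R,3R)-3-[(2S)-1-[(tert-butyldiphenylsilyl)oxy]propan-2-yl]-2-methyloxiran-2-yl]methanol
Product: 10 (2S,4R)-5-[(tert-butyldiphenylsilyl)oxy]-2,4-dimethylpentane-1,2-diol
Conditions: LiAlH4 (2 equiv), THF, 0 °C → rt; aqueous potassium sodium tartrate work-up
Reagents that add atoms: none
Why: Hydride opens the trisubstituted epoxide by SN2 attack at the CH carbon because the fully substituted carbon cannot be attacked from the back, so the bond between oxygen and the quaternary carbon and its configuration are kept and the tertiary 1,2-diol results.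

Step 9
Reactants: 10 (2S,4R)-5-[(tert-butyldiphenylsilyl)oxy]-2,4-dimethylpentane-1,2-diol
Product: 11 (2S,4R)-5-[(tert-butyldiphenylsilyl)oxy]-2-hydroxy-2,4-dimethylpentyl 4-methylbenzenesulfonate
Conditions: TsCl (1.2 equiv), Et3N, DMAP (cat.), CH2Cl2, 0 °C
Reagents that add atoms: 4-methylbenzenesulfonyl chloride, Cc1ccc(cc1)S(Cl)(=O)=O
Why: Sulfonylation is selective for the primary hydroxyl because the tertiary hydroxyl is too hindered to react with TsCl.

Step 10
Reactants: 11 (2S,4R)-5-[(tert-butyldiphenylsilyl)oxy]-2-hydroxy-2,4-dimethylpentyl 4-methylbenzenesulfonate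
Product: 12 tert-butyl{(2R)-2-methyl-3-[(2S)-2-methyloxiran-2-yl]propoxy}diphenylsilane
Conditions: K2CO3, MeOH, 0 °C → rt
Reagents that add atoms: none
Why: Intramolecular Williamson etherification (3-exo-tet displacement of tosylate by the tertiary alkoxide) closes the terminal epoxide without breaking the bond between oxygen and the stereocentre.

Step 11
Reactants: 13 11-bromoundec-1-ene; 14 iodobenzene
Product: 16 (11-bromoundecyl)benzene, via 9-(11-bromoundecyl)-9-BBN 15 (not isolated)
Conditions: 9-BBN (1.1 equiv), THF, 0 °C → rt; then 14, Pd(dppf)Cl2 (3 mol %), Cs2CO3, DMF/H2O, rt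
Reagents that add atoms: none
Why: Anti-Markovnikov hydroboration followed by B-alkyl Suzuki–Miyaura coupling joins the primary alkylborane to iodobenzene at room temperature, where the primary alkyl bromide does not undergo oxidative addition.

Step 12
Reactants: 12 tert-butyl{(2R)-2-methyl-3-[(2S)-2-methyloxiran-2-yl]propoxy}diphenylsilane; 16 (11-bromoundecyl)benzene
Product: 18 (2R,4R)-1-[(tert-butyldiphenylsilyl)oxy]-2,4-dimethyl-16-phenylhexadecan-4-ol, via (11-phenylundecyl)magnesium bromide 17 (not isolated)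
Conditions: 16, Mg, THF, 40 °C; then CuI (10 mol %), 12, THF, −30 → 0 °C; aqueous work-up
Reagents that add atoms: none
Why: In this copper-catalysed Grignard epoxide opening the organocopper species attacks the unsubstituted CH2 of the 2,2-disubstituted epoxide in SN2 fashion, which forms the C–C bond without touching the quaternary stereocentre.

Step 13
Reactants: 18 (2R,4R)-1-[(tert-butyldiphenylsilyl)oxy]-2,4-dimethyl-16-phenylhexadecan-4-ol
Product: 19 (2R,4R)-2,4-dimethyl-16-phenylhexadecane-1,4-diol
Conditions: Bu4NF (1.5 equiv), THF, rt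
Reagents that add atoms: none
Why: Fluoride-mediated desilylation is driven by the strong Si–F bond and leaves the tertiary alcohol and both stereocentres untouched.

Step 14
Reactants: 19 (2R,4R)-2,4-dimethyl-16-phenylhexadecane-1,4-diol
Product: 22 (3R,5R)-3,5-dimethyl-5-(12-phenyldodecyl)oxolan-2-one, via hydroxy aldehyde 20 (not isolated), via lactol 21 (not isolated)
Conditions: TEMPO (20 mol %), PhI(OAc)2 (3 equiv), CH2Cl2, rt
Reagents that add atoms: none
Why: In this TEMPO/PhI(OAc)2 oxidative lactonization the oxoammonium species oxidizes only the primary alcohol, the γ-hydroxy aldehyde closes to the five-membered lactol, and a second oxidation gives the lactone under mildly acidic conditions that neither epimerize C3 nor ionize the tertiary C–O bond.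

## Compound list

1 | 2-methylpropane-1,3-diol | CC(CO)CO | starting material
2 | (2S)-3-hydroxy-2-methylpropyl acetate | CC(=O)OC[C@@H](C)CO | intermediate
3 | (2R)-3-[(tert-butyldiphenylsilyl)oxy]-2-methylpropyl acetate | CC(=O)OC[C@@H](C)CO[Si](c1ccccc1)(c1ccccc1)C(C)(C)C | intermediate
4 | (2R)-3-[(tert-butyldiphenylsilyl)oxy]-2-methylpropan-1-ol | OC[C@@H](C)CO[Si](c1ccccc1)(c1ccccc1)C(C)(C)C | intermediate
5 | (2S)-3-[(tert-butyldiphenylsilyl)oxy]-2-methylpropanal | O=C[C@@H](C)CO[Si](c1ccccc1)(c1ccccc1)C(C)(C)C | intermediate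
6 | ethyl 2-(triphenylphosphoranylidene)propanoate | CCOC(=O)C(C)=P(c1ccccc1)(c1ccccc1)c1ccccc1 | starting material
7 | ethyl (2E,4R)-5-[(tert-butyldiphenylsilyl)oxy]-2,4-dimethylpent-2-enoate | CCOC(=O)/C(C)=C/[C@@H](C)CO[Si](c1ccccc1)(c1ccccc1)C(C)(C)C | intermediate
8 | (2E,4R)-5-[(tert-butyldiphenylsilyl)oxy]-2,4-dimethylpent-2-en-1-ol | OC/C(C)=C/[C@@H](C)CO[Si](c1ccccc1)(c1ccccc1)C(C)(C)C | intermediate
9 | [(2R,3R)-3-[(2S)-1-[(tert-butyldiphenylsilyl)oxy]propan-2-yl]-2-methyloxiran-2-yl]methanol | OC[C@@]1(C)O[C@@H]1[C@@H](C)CO[Si](c2ccccc2)(c2ccccc2)C(C)(C)C | intermediate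
10 | (2S,4R)-5-[(tert-butyldiphenylsilyl)oxy]-2,4-dimethylpentane-1,2-diol | OC[C@@](C)(O)C[C@@H](C)CO[Si](c1ccccc1)(c1ccccc1)C(C)(C)C | intermediate
11 | (2S,4R)-5-[(tert-butyldiphenylsilyl)oxy]-2-hydroxy-2,4-dimethylpentyl 4-methylbenzenesulfonate | Cc1ccc(cc1)S(=O)(=O)OC[C@@](C)(O)C[C@@H](C)CO[Si](c1ccccc1)(c1ccccc1)C(C)(C)C | intermediate
12 | tert-butyl{(2R)-2-methyl-3-[(2S)-2-methyloxiran-2-yl]propoxy}diphenylsilane | C1O[C@@]1(C)C[C@@H](C)CO[Si](c2ccccc2)(c2ccccc2)C(C)(C)C | intermediate
13 | 11-bromoundec-1-ene | C=CCCCCCCCCCBr | starting material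
14 | iodobenzene | Ic1ccccc1 | starting material
15 | 9-(11-bromoundecyl)-9-borabicyclo[3.3.1]nonane | BrCCCCCCCCCCCB1C2CCCC1CCC2 | intermediate
16 | (11-bromoundecyl)benzene | BrCCCCCCCCCCCc1ccccc1 | intermediate
17 | (11-phenylundecyl)magnesium bromide | Br[Mg]CCCCCCCCCCCc1ccccc1 | intermediate
18 | (2R,4R)-1-[(tert-butyldiphenylsilyl)oxy]-2,4-dimethyl-16-phenylhexadecan-4-ol | O[C@](C)(CCCCCCCCCCCCc1ccccc1)C[C@@H](C)CO[Si](c1ccccc1)(c1ccccc1)C(C)(C)C | intermediate
19 | (2R,4R)-2,4-dimethyl-16-phenylhexadecane-1,4-diol | O[C@](C)(CCCCCCCCCCCCc1ccccc1)C[C@@H](C)CO | intermediate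
20 | (2R,4R)-4-hydroxy-2,4-dimethyl-16-phenylhexadecanal | C[C@@H](C=O)C[C@](C)(O)CCCCCCCCCCCCc1ccccc1 | intermediate
21 | (3R,5R)-3,5-dimethyl-5-(12-phenyldodecyl)oxolan-2-ol (both anomers) | C[C@@H]1C[C@@](C)(CCCCCCCCCCCCc2ccccc2)OC1O | intermediate
22 | (3R,5R)-3,5-dimethyl-5-(12-phenyldodecyl)oxolan-2-one | C[C@@H]1C[C@@](C)(CCCCCCCCCCCCc2ccccc2)OC1=O | target

## Step count and risks

Total steps: 14. Longest linear sequence: 13 (steps 1–10 and 12–14; step 11 is the side branch).

Three steps most likely to fail: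

**Step 8 (hydride opening of 9).** The CH carbon sits between a quaternary and a branched carbon, and the free hydroxyl can redirect hydride to the wrong carbon or allow Payne rearrangement. Prolonged LiAlH4 contact can also erode the silyl ether. The fallback sets out from 9 (and uses 17 made as in step 12) and comes back at 18, by-passing 10–12. Tf2O/2,6-lutidine (CH2Cl2, −78 °C) turns 9 into the epoxy triflate [(2R,3R)-3-[(2S)-1-[(tert-butyldiphenylsilyl)oxy]propan-2-yl]-2-methyloxiran-2-yl]methyl trifluoromethanesulfonate F1. Grignard 17 with catalytic CuBr·SMe2 (Et2O/THF, −78 → −40 °C) displaces the triflate and gives the chain-extended epoxide tert-butyl{(2S)-2-[(2R,3R)-3-methyl-3-(12-phenyldodecyl)oxiran-2-yl]propoxy}diphenylsilane F2. LiBHEt3 (THF, 0 °C → rt) then opens F2 at the CH carbon, with no neighbouring hydroxyl to interfere, and gives 18.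

**Step 12 (Grignard formation and copper-catalysed opening of 12).** Wurtz coupling of 16, bromohydrin formation or rearrangement of the epoxide by MgBr2, and slow attack next to the quaternary carbon are the failure modes. The fallback sets out from 10 and 16 and comes back at 18, replacing the epoxide opening by olefination and hydrogenation. SO3·pyridine/DMSO/i-Pr2NEt (CH2Cl2, 0 °C) oxidizes the primary alcohol of 10 to the non-epimerizable α-hydroxy aldehyde (2S,4R)-5-[(tert-butyldiphenylsilyl)oxy]-2-hydroxy-2,4-dimethylpentanal F3. PPh3 (MeCN, reflux) converts 16 into (11-phenylundecyl)triphenylphosphonium bromide F4. The ylide from F4 (NaN(SiMe3)2, 2.2 equiv of ylide, THF, −78 → 0 °C) reacts with F3 to give the alkene (2R,4S,5Z)-1-[(tert-butyldiphenylsilyl)oxy]-2,4-dimethyl-16-phenylhexadec-5-en-4-ol F5. H2 over Pd/C (EtOAc, rt) saturates F5 to 18.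

**Step 1 (lipase desymmetrization).** The ee depends on stopping at the right conversion, and 2 can lose ee by 1,3-acyl migration. The fallback sets out from 1 and comes back at 4, using the same enzyme class in hydrolytic mode. Ac2O/pyridine gives 2-methylpropane-1,3-diyl diacetate F6. The lipase in pH 7 phosphate buffer hydrolyses the same enantiotopic group and leaves the antipodal monoester (2R)-3-hydroxy-2-methylpropyl acetate F7. Because F7 is the mirror image of 2, the ends are then protected in the opposite order. TrCl/Et3N/DMAP gives (2R)-2-methyl-3-(triphenylmethoxy)propyl acetate F8. K2CO3/MeOH gives (2S)-2-methyl-3-(triphenylmethoxy)propan-1-ol F9. TBDPSCl/imidazole gives tert-butyl[(2R)-2-methyl-3-(triphenylmethoxy)propoxy]diphenylsilane F10. TsOH (cat.) in MeOH/CH2Cl2 at 0 °C removes the trityl group and gives 4.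

## Further compounds

F1 | step 8 | [(2R,3R)-3-[(2S)-1-[(tert-butyldiphenylsilyl)oxy]propan-2-yl]-2-methyloxiran-2-yl]methyl trifluoromethanesulfonate | FC(F)(F)S(=O)(=O)OC[C@@]1(C)O[C@@H]1[C@@H](C)CO[Si](c2ccccc2)(c2ccccc2)C(C)(C)C
F2 | step 8 | tert-butyl{(2S)-2-[(2R,3R)-3-methyl-3-(12-phenyldodecyl)oxiran-2-yl]propoxy}diphenylsilane | c1ccccc1CCCCCCCCCCCC[C@@]2(C)O[C@@H]2[C@@H](C)CO[Si](c3ccccc3)(c3ccccc3)C(C)(C)C
F3 | step 12 | (2S,4R)-5-[(tert-butyldiphenylsilyl)oxy]-2-hydroxy-2,4-dimethylpentanal | O=C[C@@](C)(O)C[C@@H](C)CO[Si](c1ccccc1)(c1ccccc1)C(C)(C)C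
F4 | step 12 | (11-phenylundecyl)triphenylphosphonium bromide | [Br-].c1ccccc1CCCCCCCCCCC[P+](c1ccccc1)(c1ccccc1)c1ccccc1
F5 | step 12 | (2R,4S,5Z)-1-[(tert-butyldiphenylsilyl)oxy]-2,4-dimethyl-16-phenylhexadec-5-en-4-ol | c1ccccc1CCCCCCCCCC/C=C\[C@@](C)(O)C[C@@H](C)CO[Si](c1ccccc1)(c1ccccc1)C(C)(C)C
F6 | step 1 | 2-methylpropane-1,3-diyl diacetate | CC(=O)OCC(C)COC(C)=O
F7 | step 1 | (2R)-3-hydroxy-2-methylpropyl acetate | CC(=O)OC[C@H](C)CO
F8 | step 1 | (2R)-2-methyl-3-(triphenylmethoxy)propyl acetate | CC(=O)OC[C@H](C)COC(c1ccccc1)(c1ccccc1)c1ccccc1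
F9 | step 1 | (2S)-2-methyl-3-(triphenylmethoxy)propan-1-ol | OC[C@H](C)COC(c1ccccc1)(c1ccccc1)c1ccccc1
F10 | step 1 | tert-butyl[(2R)-2-methyl-3-(triphenylmethoxy)propoxy]diphenylsilane | CC(C)(C)[Si](c1ccccc1)(c1ccccc1)OC[C@H](C)COC(c1ccccc1)(c1ccccc1)c1ccccc1
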